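**Strategy**

Ring A (C4a, C5, C6, C7, C8, C8a; naphthalene numbering) holds an α-ketol, the C6 ketone beside the C7 carbinol, which is the retron of an acyloin (α-ketol) rearrangement. Ring A is therefore carried as a cyclopentene whose tertiary carbinol carbon bears a masked formyl group. Unmasking lets a ring bond migrate to the formyl carbon: one operation inserts that carbon as C7, turns the carbinol into the C6 ketone, completes the C3=C4–C4a=C5–C6=O dienone and leaves the C7 hydroxyl trans to the C8a methyl. The precursor is a 7,7a-dimethylhydrindadiene, already acylated at the ring B oxygen, made from a quinone monoketal by asymmetric conjugate addition, two alkylations and cyclopentenone annulation.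

Key step: step 14

Assumption: (2S,3S)-2,3-dimethyloxirane (trans-2,3-epoxybutane, single enantiomer) is taken as a commercial compound; ring B is the ring that carries the ester oxygen.

**Route**

Step 1
Reactants: 1 4,4-dimethoxycyclohexa-2,5-dien-1-one
Product: 2 (5R)-4,4-dimethoxy-5-methylcyclohex-2-en-1-one
Conditions: Me2Zn (1.5 equiv), Cu(OTf)2 (2 mol %), BINOL-derived phosphoramidite ligand (4 mol %, the enantiomer that gives 5R), toluene, −25 °C; aq. NH4Cl
Reagents that add atoms: dimethylzinc, C[Zn]C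
Why: Copper-catalysed asymmetric conjugate addition of a dialkylzinc to a quinone monoketal; the two enone halves are homotopic and the chiral copper–phosphoramidite complex selects one face, which sets C5 (the later C1 of the target), while the zinc enolate resists a second addition.

Step 2
Reactants: 2 (5R)-4,4-dimethoxy-5-methylcyclohex-2-en-1-one
Product: 3 (5R,6R)-4,4-dimethoxy-5,6-dimethylcyclohex-2-en-1-one
Conditions: LDA (1.1 equiv), THF, −78 °C; MeI, −78 → 0 °C
Reagents that add atoms: iodomethane, CI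
Why: Kinetic α′-deprotonation of the enone and SN2 methylation of the lithium enolate (enolate alkylation); the methyl should enter anti to the C5 methyl (trans isomer), but C6 becomes planar again in step 3, so either epimer serves.

Step 3
Reactants: 3 (5R,6R)-4,4-dimethoxy-5,6-dimethylcyclohex-2-en-1-one
Product: 4 (5R,6R)-4,4-dimethoxy-5,6-dimethyl-6-(2-methylprop-2-en-1-yl)cyclohex-2-en-1-one
Conditions: LDA (1.2 equiv), THF, −78 → 0 °C; 3-bromo-2-methylprop-1-ene, DMPU, −78 → −20 °C
Reagents that add atoms: 3-bromo-2-methylprop-1-ene, C=C(C)CBr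
Why: Alkylation of the tetrasubstituted α′-enolate, as in the classical alkylation of 2,3-dimethylcyclohexanone enolates; the allylic bromide should enter anti to the pseudo-axial C5 methyl (1,2-induction), which sets the quaternary carbon with the two methyl groups cis.

Step 4
Reactants: 4 (5R,6R)-4,4-dimethoxy-5,6-dimethyl-6-(2-methylprop-2-en-1-yl)cyclohex-2-en-1-one
Product: 5 (5R,6R)-4,4-dimethoxy-5,6-dimethyl-6-(2-oxopropyl)cyclohex-2-en-1-one
Conditions: O3, CH2Cl2–MeOH (4:1), NaHCO3, −78 °C (Sudan red 7B as end-point indicator); Me2S, −78 → 20 °C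
Reagents that add atoms: ozone, [O-][O+]=O
Why: Ozonolysis with reductive work-up; the electron-rich 1,1-disubstituted alkene should react far faster than the electron-poor enone, and the neutral conditions spare the ketal.

Step 5
Reactants: 5 (5R,6R)-4,4-dimethoxy-5,6-dimethyl-6-(2-oxopropyl)cyclohex-2-en-1-one
Product: 6 (7R,7aR)-6,6-dimethoxy-7,7a-dimethyl-1,6,7,7a-tetrahydro-2H-inden-2-one
Conditions: KOH (0.3 equiv), MeOH, 50 °C
Reagents that add atoms: none
Why: Intramolecular aldol condensation (cyclopentenone annulation): the methyl ketone enolate adds to the ring carbonyl in a five-membered closure and dehydration gives the cross-ring dienone; the quaternary centre cannot epimerise and the ketal is stable to base.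

Step 6
Reactants: 6 (7R,7aR)-6,6-dimethoxy-7,7a-dimethyl-1,6,7,7a-tetrahydro-2H-inden-2-one
Product: 7 (2S,7R,7aR)-2-(1,3-dithian-2-yl)-6,6-dimethoxy-7,7a-dimethyl-2,6,7,7a-tetrahydro-1H-inden-2-ol
Conditions: 1,3-dithiane, n-BuLi, THF, −30 °C; then 6, −78 °C; H2O
Reagents that add atoms: 2-lithio-1,3-dithiane, [Li]C1SCCCS1 (generated from 1,3-dithiane, C1CSCSC1, and n-BuLi)
Why: Corey–Seebach 1,2-addition of a formyl anion equivalent to the cyclopentenone carbonyl (THF without HMPA favours 1,2 over conjugate addition); attack anti to the angular methyl should give 2S, but this carbon later becomes the C6 ketone, so its configuration is immaterial.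

Step 7
Reactants: 7 (2S,7R,7aR)-2-(1,3-dithian-2-yl)-6,6-dimethoxy-7,7a-dimethyl-2,6,7,7a-tetrahydro-1H-inden-2-ol
Product: 8 (2S,7R,7aR)-2-(1,3-dithian-2-yl)-2-hydroxy-7,7a-dimethyl-1,2,7,7a-tetrahydro-6H-inden-6-one
Conditions: PPTS (0.1 equiv), acetone–H2O (10:1), 0 → 20 °C
Reagents that add atoms: water, O
Why: Acetal hydrolysis through a diene-stabilised oxocarbenium ion, which should form under much milder acid than ionisation of the tertiary carbinol; once the dienone exists the diene is electron-poor and the carbinol is safe, and the dithiane is acid-stable.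

Step 8
Reactants: 8 (2S,7R,7aR)-2-(1,3-dithian-2-yl)-2-hydroxy-7,7a-dimethyl-1,2,7,7a-tetrahydro-6H-inden-6-one
Product: 9 (2S,6S,7R,7aR)-2-(1,3-dithian-2-yl)-7,7a-dimethyl-2,6,7,7a-tetrahydro-1H-indene-2,6-diol
Conditions: NaBH4, CeCl3·7H2O, MeOH, −78 °C
Reagents that add atoms: none
Why: Luche 1,2-reduction of the dienone carbonyl; hydride should arrive on the face opposite the angular C7a methyl and the cis C7 methyl, which places the new hydroxyl cis to both methyl groups (6S).

Step 9
Reactants: 10 (2S,3S)-2,3-dimethyloxirane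
Product: 11 (2S,3S)-3-methylpent-4-en-2-ol
Conditions: vinylmagnesium bromide, CuI (10 mol %), THF, −30 → 0 °C; 1 M HCl
Reagents that add atoms: vinylmagnesium bromide, C=C[Mg]Br
Why: Copper-catalysed SN2 opening of the epoxide with inversion at the attacked carbon; the two epoxide carbons are homotopic, so one syn (2S,3S) product should form and both stereocentres come from the epoxide.

Step 10
Reactants: 11 (2S,3S)-3-methylpent-4-en-2-ol
Product: 12 tert-butyl(dimethyl){[(2S,3S)-3-methylpent-4-en-2-yl]oxy}silane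
Conditions: TBSCl, imidazole, DMF, 20 °C
Reagents that add atoms: tert-butyldimethylsilyl chloride, CC(C)(C)[Si](C)(C)Cl
Why: Standard silylation of a secondary alcohol; it keeps the hydroxyl from competing as an acyl acceptor in step 13.

Step 11
Reactants: 12 tert-butyl(dimethyl){[(2S,3S)-3-methylpent-4-en-2-yl]oxy}silane; 13 methyl (2E,4E)-hexa-2,4-dienoate
Product: 14 methyl (2E,4E,6S,7S)-7-[(tert-butyldimethylsilyl)oxy]-6-methylocta-2,4-dienoate
Conditions: second-generation Hoveyda–Grubbs catalyst (5 mol %), 13 (3 equiv), CH2Cl2, 40 °C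
Reagents that add atoms: none
Why: Ene–diene cross-metathesis at the distal, more electron-rich 4,5-alkene of the sorbate with loss of propene; the conjugated 2,3-alkene is inert and the new disubstituted alkene should form as the E isomer.

Step 12
Reactants: 14 methyl (2E,4E,6S,7S)-7-[(tert-butyldimethylsilyl)oxy]-6-methylocta-2,4-dienoate
Product: 15 (2E,4E,6S,7S)-7-[(tert-butyldimethylsilyl)oxy]-6-methylocta-2,4-dienoic acid
Conditions: LiOH, THF–MeOH–H2O, 20 °C; then 1 M HCl to pH 4, 0 °C
Reagents that add atoms: lithium hydroxide, [Li+].[OH-]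
Why: Saponification of the methyl ester; the secondary silyl ether and the diene geometry should survive hydroxide and brief mild acidification.

Step 13
Reactants: 9 (2S,6S,7R,7aR)-2-(1,3-dithian-2-yl)-7,7a-dimethyl-2,6,7,7a-tetrahydro-1H-indene-2,6-diol; 15 (2E,4E,6S,7S)-7-[(tert-butyldimethylsilyl)oxy]-6-methylocta-2,4-dienoic acid
Product: 17 (2S,6S,7R,7aR)-2-(1,3-dithian-2-yl)-2-hydroxy-7,7a-dimethyl-2,6,7,7a-tetrahydro-1H-inden-6-yl (2E,4E,6S,7S)-7-[(tert-butyldimethylsilyl)oxy]-6-methylocta-2,4-dienoate, via Yamaguchi mixed anhydride 16 (not isolated)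
Conditions: 15, 2,4,6-trichlorobenzoyl chloride, Et3N, toluene, 20 °C; then 9, DMAP, toluene, 20 → 40 °C
Reagents that add atoms: 2,4,6-trichlorobenzoyl chloride, O=C(Cl)c1c(Cl)cc(Cl)cc1Cl (its atoms stay only in intermediate 16)
Why: Yamaguchi esterification; only the secondary allylic hydroxyl should be acylated, the tertiary carbinol is too hindered, and acylation on oxygen retains the 6S configuration.

Step 14
Reactants: 17 (2S,6S,7R,7aR)-2-(1,3-dithian-2-yl)-2-hydroxy-7,7a-dimethyl-2,6,7,7a-tetrahydro-1H-inden-6-yl (2E,4E,6S,7S)-7-[(tert-butyldimethylsilyl)oxy]-6-methylocta-2,4-dienoate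
Product: 19 (1R,2S,7R,8aR)-7-hydroxy-1,8a-dimethyl-6-oxo-1,2,6,7,8,8a-hexahydronaphthalen-2-yl (2E,4E,6S,7S)-7-[(tert-butyldimethylsilyl)oxy]-6-methylocta-2,4-dienoate, via hydroxy aldehyde 18 (not isolated)
Conditions: MeI, CaCO3, MeCN–H2O (9:1), 40 °C; then solvent exchange to toluene, DBU (0.2 equiv), 50 °C, argon
Reagents that add atoms: water, O
Why: S-Methylation and hydrolysis unmask the tertiary α-hydroxy aldehyde 18, whose alkoxide undergoes an α-ketol (acyloin) rearrangement: a ring C–C bond on the carbinol carbon migrates to the formyl carbon, so the formyl carbon enters the ring as C7 and the carbinol carbon becomes the C6 ketone. The closest known reaction type is the base- or Lewis-acid-mediated ring enlargement of 1-hydroxycycloalkanecarbaldehydes and the D-homoannulation of 17-hydroxy-20-oxo steroids. Ring A is not closed end to end; it grows from the cyclopentene by this 1,2-shift, a one-carbon enlargement from five to six members. The only new stereocentre, C7, is set under thermodynamic control through the enediol, with the hydroxyl pseudo-equatorial and trans to the axial C8a methyl. The step needs regiochemical convergence and chemoselectivity: migration of either the CH2 or the alkenyl carbon gives ketols that meet, by enediol tautomerism, at the same conjugated 7-hydroxy dienone, which is the thermodynamic sink (aldehyde to ketone, strain relief, new conjugation), and neutral unmasking plus a catalytic amidine base should leave the dienoate ester and the silyl ether untouched.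

Step 15
Reactants: 19 (1R,2S,7R,8aR)-7-hydroxy-1,8a-dimethyl-6-oxo-1,2,6,7,8,8a-hexahydronaphthalen-2-yl (2E,4E,6S,7S)-7-[(tert-butyldimethylsilyl)oxy]-6-methylocta-2,4-dienoate
Product: 20 (1R,2S,7R,8aR)-7-hydroxy-1,8a-dimethyl-6-oxo-1,2,6,7,8,8a-hexahydronaphthalen-2-yl (2E,4E,6S,7S)-7-hydroxy-6-methylocta-2,4-dienoate
Conditions: HF·pyridine, pyridine–THF, 0 → 20 °C
Reagents that add atoms: none
Why: Fluoride-mediated desilylation under buffered conditions; the α-ketol, the dienone and the allylic ester should tolerate it and no stereocentre is touched.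

**Compound list**

1 | 4,4-dimethoxycyclohexa-2,5-dien-1-one | COC1(OC)C=CC(=O)C=C1 | starting material
2 | (5R)-4,4-dimethoxy-5-methylcyclohex-2-en-1-one | COC1(OC)C=CC(=O)C[C@H]1C | intermediate
3 | (5R,6R)-4,4-dimethoxy-5,6-dimethylcyclohex-2-en-1-one | COC1(OC)C=CC(=O)[C@H](C)[C@H]1C | intermediate
4 | (5R,6R)-4,4-dimethoxy-5,6-dimethyl-6-(2-methylprop-2-en-1-yl)cyclohex-2-en-1-one | COC1(OC)C=CC(=O)[C@@](CC(C)=C)(C)[C@H]1C | intermediate
5 | (5R,6R)-4,4-dimethoxy-5,6-dimethyl-6-(2-oxopropyl)cyclohex-2-en-1-one | COC1(OC)C=CC(=O)[C@@](CC(C)=O)(C)[C@H]1C | intermediate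
6 | (7R,7aR)-6,6-dimethoxy-7,7a-dimethyl-1,6,7,7a-tetrahydro-2H-inden-2-one | COC1(OC)C=CC2=CC(=O)C[C@]2(C)[C@H]1C | intermediate
7 | (2S,7R,7aR)-2-(1,3-dithian-2-yl)-6,6-dimethoxy-7,7a-dimethyl-2,6,7,7a-tetrahydro-1H-inden-2-ol | COC1(OC)C=CC2=C[C@](O)(C3SCCCS3)C[C@]2(C)[C@H]1C | intermediate
8 | (2S,7R,7aR)-2-(1,3-dithian-2-yl)-2-hydroxy-7,7a-dimethyl-1,2,7,7a-tetrahydro-6H-inden-6-one | O=C1C=CC2=C[C@](O)(C3SCCCS3)C[C@]2(C)[C@H]1C | intermediate
9 | (2S,6S,7R,7aR)-2-(1,3-dithian-2-yl)-7,7a-dimethyl-2,6,7,7a-tetrahydro-1H-indene-2,6-diol | O[C@H]1C=CC2=C[C@](O)(C3SCCCS3)C[C@]2(C)[C@H]1C | intermediate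
10 | (2S,3S)-2,3-dimethyloxirane | C[C@@H]1O[C@H]1C | starting material
11 | (2S,3S)-3-methylpent-4-en-2-ol | C[C@H](O)[C@@H](C)C=C | intermediate
12 | tert-butyl(dimethyl){[(2S,3S)-3-methylpent-4-en-2-yl]oxy}silane | C[C@H](O[Si](C)(C)C(C)(C)C)[C@@H](C)C=C | intermediate
13 | methyl (2E,4E)-hexa-2,4-dienoate | C/C=C/C=C/C(=O)OC | starting material
14 | methyl (2E,4E,6S,7S)-7-[(tert-butyldimethylsilyl)oxy]-6-methylocta-2,4-dienoate | C[C@H](O[Si](C)(C)C(C)(C)C)[C@@H](C)/C=C/C=C/C(=O)OC | intermediate
15 | (2E,4E,6S,7S)-7-[(tert-butyldimethylsilyl)oxy]-6-methylocta-2,4-dienoic acid | C[C@H](O[Si](C)(C)C(C)(C)C)[C@@H](C)/C=C/C=C/C(=O)O | intermediate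
16 | (2E,4E,6S,7S)-7-[(tert-butyldimethylsilyl)oxy]-6-methylocta-2,4-dienoic 2,4,6-trichlorobenzoic anhydride | C[C@H](O[Si](C)(C)C(C)(C)C)[C@@H](C)/C=C/C=C/C(=O)OC(=O)c1c(Cl)cc(Cl)cc1Cl | intermediate
17 | (2S,6S,7R,7aR)-2-(1,3-dithian-2-yl)-2-hydroxy-7,7a-dimethyl-2,6,7,7a-tetrahydro-1H-inden-6-yl (2E,4E,6S,7S)-7-[(tert-butyldimethylsilyl)oxy]-6-methylocta-2,4-dienoate | C[C@H](O[Si](C)(C)C(C)(C)C)[C@@H](C)/C=C/C=C/C(=O)O[C@H]1C=CC2=C[C@](O)(C3SCCCS3)C[C@]2(C)[C@H]1C | intermediate
18 | (2S,6S,7R,7aR)-2-formyl-2-hydroxy-7,7a-dimethyl-2,6,7,7a-tetrahydro-1H-inden-6-yl (2E,4E,6S,7S)-7-[(tert-butyldimethylsilyl)oxy]-6-methylocta-2,4-dienoate | C[C@H](O[Si](C)(C)C(C)(C)C)[C@@H](C)/C=C/C=C/C(=O)O[C@H]1C=CC2=C[C@](O)(C=O)C[C@]2(C)[C@H]1C | intermediate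
19 | (1R,2S,7R,8aR)-7-hydroxy-1,8a-dimethyl-6-oxo-1,2,6,7,8,8a-hexahydronaphthalen-2-yl (2E,4E,6S,7S)-7-[(tert-butyldimethylsilyl)oxy]-6-methylocta-2,4-dienoate | C[C@H](O[Si](C)(C)C(C)(C)C)[C@@H](C)/C=C/C=C/C(=O)O[C@H]1C=CC2=CC(=O)[C@H](O)C[C@]2(C)[C@H]1C | intermediate
20 | (1R,2S,7R,8aR)-7-hydroxy-1,8a-dimethyl-6-oxo-1,2,6,7,8,8a-hexahydronaphthalen-2-yl (2E,4E,6S,7S)-7-hydroxy-6-methylocta-2,4-dienoate | C[C@H](O)[C@@H](C)/C=C/C=C/C(=O)O[C@H]1C=CC2=CC(=O)[C@H](O)C[C@]2(C)[C@H]1C | target

**Step count**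

Total step count: 15. Longest linear sequence: 11 steps (steps 1–8, then 13–15); the acid fragment takes steps 9–12.

**Steps most likely to fail, with fallbacks**

Step 14. The 1,2-shift may stall at the hydroxy aldehyde, or water may be lost from the tertiary, doubly allylic carbinol before a bond migrates. The fallback sets out from 17 and comes back at 19, and ring A still arises by one-carbon enlargement of the five-membered ring. Compound 17 is unmasked as in step 14 to 18, which is cleaved with NaIO4 in THF–H2O, without base treatment, to the cyclopentenone ester (6S,7R,7aR)-7,7a-dimethyl-2-oxo-2,6,7,7a-tetrahydro-1H-inden-6-yl (2E,4E,6S,7S)-7-[(tert-butyldimethylsilyl)oxy]-6-methylocta-2,4-dienoate F1. Homologation of this ketone with TMSCHN2 and Sc(OTf)3 in CH2Cl2 (migration of the CH2 carbon expected, then carbon-to-oxygen silyl shift) should give the enol silane (1R,2S,8aR)-1,8a-dimethyl-6-[(trimethylsilyl)oxy]-1,2,8,8a-tetrahydronaphthalen-2-yl (2E,4E,6S,7S)-7-[(tert-butyldimethylsilyl)oxy]-6-methylocta-2,4-dienoate F2. Rubottom oxidation (mCPBA, NaHCO3, CH2Cl2, −20 °C) on the face away from the C8a methyl should give the silyloxy ketone (1R,2S,7R,8aR)-1,8a-dimethyl-6-oxo-7-[(trimethylsilyl)oxy]-1,2,6,7,8,8a-hexahydronaphthalen-2-yl (2E,4E,6S,7S)-7-[(tert-butyldimethylsilyl)oxy]-6-methylocta-2,4-dienoate F3, and citric acid in aqueous THF then frees 19.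

Step 7. The acid needed to open the ketal may instead ionise or dehydrate the tertiary, doubly allylic carbinol, or trigger sulfur participation from the dithiane. The fallback sets out from 6 and comes back at 8 by reversing the order of events. The ketal of 6 is hydrolysed first (1 M HCl, THF, 0 °C), when no carbinol is present, to the dienedione (7R,7aR)-7,7a-dimethyl-7,7a-dihydro-1H-indene-2,6-dione F4. The dithiane is then added as its cerium reagent (2-lithio-1,3-dithiane, CeCl3, THF, −78 °C); this weakly basic nucleophile should select the unhindered cyclopentenone carbonyl over the six-ring carbonyl flanked by the methyl-bearing C7, and it gives 8 directly.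

Step 3. Facial selectivity in the alkylation of the hindered tetrasubstituted enolate may be poor, or O-alkylation and slow conversion may intervene. The fallback sets out from 3 and comes back at 4 with catalyst control over the new quaternary centre. The potassium enolate of 3 (KHMDS, THF, −78 °C) is trapped on oxygen with 2-methylprop-2-en-1-yl chloroformate to give the enol carbonate (3R)-4,4-dimethoxy-2,3-dimethylcyclohexa-1,5-dien-1-yl 2-methylprop-2-en-1-yl carbonate F5. Decarboxylative allylic alkylation with Pd2(dba)3 (zerovalent palladium) and the t-Bu-PHOX ligand enantiomer matched to the substrate bias (toluene, 30 °C) should then deliver 4.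

Further compounds
F1 | step 14 | (6S,7R,7aR)-7,7a-dimethyl-2-oxo-2,6,7,7a-tetrahydro-1H-inden-6-yl (2E,4E,6S,7S)-7-[(tert-butyldimethylsilyl)oxy]-6-methylocta-2,4-dienoate | C[C@H](O[Si](C)(C)C(C)(C)C)[C@@H](C)/C=C/C=C/C(=O)O[C@H]1C=CC2=CC(=O)C[C@]2(C)[C@H]1C
F2 | step 14 | (1R,2S,8aR)-1,8a-dimethyl-6-[(trimethylsilyl)oxy]-1,2,8,8a-tetrahydronaphthalen-2-yl (2E,4E,6S,7S)-7-[(tert-butyldimethylsilyl)oxy]-6-methylocta-2,4-dienoate | C[C@H](O[Si](C)(C)C(C)(C)C)[C@@H](C)/C=C/C=C/C(=O)O[C@H]1C=CC2=CC(O[Si](C)(C)C)=CC[C@]2(C)[C@H]1C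
F3 | step 14 | (1R,2S,7R,8aR)-1,8a-dimethyl-6-oxo-7-[(trimethylsilyl)oxy]-1,2,6,7,8,8a-hexahydronaphthalen-2-yl (2E,4E,6S,7S)-7-[(tert-butyldimethylsilyl)oxy]-6-methylocta-2,4-dienoate | C[C@H](O[Si](C)(C)C(C)(C)C)[C@@H](C)/C=C/C=C/C(=O)O[C@H]1C=CC2=CC(=O)[C@H](O[Si](C)(C)C)C[C@]2(C)[C@H]1C
F4 | step 7 | (7R,7aR)-7,7a-dimethyl-7,7a-dihydro-1H-indene-2,6-dione | O=C1C=CC2=CC(=O)C[C@]2(C)[C@H]1C
F5 | step 3 | (3R)-4,4-dimethoxy-2,3-dimethylcyclohexa-1,5-dien-1-yl 2-methylprop-2-en-1-yl carbonate | COC1(OC)C=CC(OC(=O)OCC(C)=C)=C(C)[C@H]1C
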